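## Structural features

The target is a C24 chain (numbered from the lactone carbonyl C1 to the propenyl methyl C24) closed at its two ends into six-membered oxygen heterocycles. Ring A (C1–C5) is an α,β-unsaturated δ-lactone, and ring B (O, C17–C21) is an oxane carrying an (E)-propenyl group at C21. The two rings are joined by C6–C16, which holds an (E,Z)-diene (C6=C7, trisubstituted Z C8=C9), the methyl-bearing sp3 centre C10, an (E,E)-diene (C12=C13, C14=C15) and the secondary carbinol C16. There are seven stereocentres: C5 (S) and C10 (R) are isolated, C16 (S) and C17 (R) are adjacent and anti, and C19 (S), C20 (R), C21 (R) are contiguous in ring B. In ring B the C17 and C21 carbon substituents are equatorial (2,6-cis), while the C19 hydroxyl and the C20 methyl are both axial. The fragile parts are the enoate of ring A (bases, nucleophiles), the doubly allylic C5–O acyloxy bond, the dienylic C16 carbinol (acid), the conjugated Z alkene (isomerisation) and the allylic ether C21–O. The real difficulty lies in stereocentres too far apart to control one another, in the Z-trisubstituted alkene inside a diene, in setting C16 during fragment union, and in a ring B with two axial groups. The key step uses the fact that C21 is both an ether carbon of ring B and allylic to C22=C23, so the O–C21 bond can be made from an allyl cation and re-opened, which places the C21 configuration under thermodynamic control.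

## Logic of the disconnections

41 ⇒ 40. Only the O19–Si bond is cut. Keeping O19 silylated to the end leaves 40 with a single free hydroxyl (the one made in the union) and puts no redox step after the union. The forward step must cleave a hindered axial silyl ether without ionising the C16 carbinol or opening ring A.

40 ⇒ 18 + 38. The C15–C16 bond is cut. It lies between the C12–C15 diene and ring B and divides the molecule into C1–C15 and C16–C24 halves of similar size. The forward step needs an alkenyl metal that tolerates the lactone and adds anti to the C17 oxygen, creating C16.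

18 ⇒ 17 ⇒ 16. No skeletal bond is cut; the C16 aldehyde is traced back to a benzyl ether that survives everything before it. The forward steps must remove benzyl without reducing the propenyl group or the allylic ring ether, and oxidise without epimerising C17.

16 ⇒ 15. The O–C21 bond of ring B is cut. C21 is allylic, so the ring can be closed from an allyl cation; the ring and the C21 centre then come from an open chain in which C21 need not be controlled. The forward step must be reversible enough to reach the 2,6-cis, E-propenyl isomer.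

15 ⇒ 11 + 12. The C21–C22 bond is cut (addition of a propenyl metal, through 13 and 14). Because both C21 epimers are usable, no selectivity is demanded; the only demand is retention of the E geometry and release of O17 after the addition, not before it.

11 ⇒ 10 ⇒ 9 ⇒ 8 ⇒ 5 + 6. The C19–C20 bond is cut (syn aldol). It sets C19 and C20 together under auxiliary control, independent of C17. The demands are reagent control over the existing C17 centre and two silyl ethers of clearly different lability on O17 and O19.

5 ⇒ 4 ⇒ 3 ⇒ 1 + 2. The C18–C19 bond is cut (epoxide opening). C17 is taken from 1, and the terminal alkene of 3 is a masked C19 aldehyde.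

38 ⇒ 37 ⇒ 35 + 36. The C2=C3 bond and the O–C1 ester bond are cut. Ring A is made last on this fragment under neutral conditions, so the enoate never meets a base or an organometallic. The catalyst must engage the two terminal alkenes and leave both dienes alone.

35 ⇒ 33 + 34. The C4–C5 bond is cut. C5 is remote from C10, so it is set by a chiral allyl reagent; the demand is high facial selectivity on a conjugated dienal.

33 ⇒ 32 ⇒ 30 + 31. The C15–I bond is traced to C15–Si, and the C7–C8 bond is cut (vinylation of the Z iodide with a three-carbon enal). The iodide needed for the union appears only after the last palladium step. The demands are retention of the Z geometry at C8=C9 and ipso-selective iodination.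

30 ⇒ 27 + 28 (through 29), 27 ⇒ 26. The C8=C9 double bond is cut; a kinetically controlled iodo-ylide olefination gives the Z iodide directly from the C9 aldehyde.

26 ⇒ 23 + 24 (through 25), 23 ⇒ 22 ⇒ 19 + 20. The C13–C14 bond and the C12–CH3 bond are cut (carbometalation of the alkyne, then coupling), then the C10–C11 bond (auxiliary alkylation), which sets C10.

## Other disconnections considered

Alternative 1: The cut removes C4–C5, C2–C3 and O–C1 of ring A. In the forward sense 2-deoxyribose-5-phosphate aldolase would add two molecules of acetaldehyde A2 to chloroacetaldehyde A1 and the product would close to the lactol A3. Oxidation and loss of the C3 hydroxyl would then give the chloromethyl lactone A4.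
- In its favour: C5 would be set by the enzyme in water with no auxiliary, and C1–C6 would arise in one operation from three two-carbon aldehydes. In atom economy and in expected enantiopurity of ring A this is the better of the two plans.
- Against it here: C3 arrives hydroxylated and C6 as CH2Cl. To reach C6=C7, A4 would need exchange of chloride for oxygen, oxidation to a labile α-acyloxy aldehyde, and an E-selective olefination in which a basic ylide meets the enoate.
- Comparison: structurally it solves only C5, which steps 19–21 also secure by a reliable reagent-controlled allylation. Mechanistically it is an enzymatic aldol against an allylboration plus metathesis. In step count ring A alone is about equal, but joining it to C7 would cost several more steps than the one-step vinylation used here. It does not address ring B or C21.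

Alternative 2: The cut is the C8=C9 double bond, made inside a temporary ring. The second-generation Grubbs catalyst RuCl2(=CHPh)(PCy3)(H2IMes) would close the methacrylate ester A5 to the lactone A6 with loss of ethylene.
- In its favour: the Z geometry is enforced by the ring, so in certainty of alkene geometry it is better than the kinetic olefination of step 16. C10 would come from a small chiral alcohol.
- Against it here: ring closure onto a 1,1-disubstituted, electron-poor alkene to give a trisubstituted one is slow. After opening of A6 both C7 and C11 are oxygenated, so C11 must be turned into a C–C bond to C12 and C7 into an aldehyde for the C6=C7 olefination, and the resulting Z α-methyl enal is prone to isomerise.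
- Comparison: structurally it addresses the same element as steps 16–17. Mechanistically it is superior in stereocontrol. In step economy it is worse for this target, because C11–C12 and C7–C8 are already in place or formed in one step in the chosen route.

Alternative 3: The cut is C17–C18 of ring B. (CH3)2AlCl would open the enol acetal A7 at the C17–O(enol) bond, and the aluminium enolate would close through C18 onto C17 to give the all-cis oxanone A8.
- In its favour: A7 would be assembled convergently from a syn β-hydroxy acid (C19–C24, propenyl group included) and an alkoxyacetaldehyde (C16–C17). C21 would be fixed by the aldol and not by equilibration, and the 2,6-cis outcome rests on a chair-like kinetic closure. In convergence and in confidence about the 2,6-cis relation it is the equal or the better of the chosen plan, and the step count to ring B would be about equal.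
- Against it here: the Lewis acid could ionise the allylic C21–O bond in place of the C17–O bond. The C20 methyl of A8 is axial and α to the ketone, so it could epimerise to the more stable equatorial isomer. C19 would still need a reduction that delivers the axial alcohol next to that axial methyl, followed by protection. The ester methylenation with Cp2TiMe2 needs heat.
- Comparison: the chosen plan takes C19 and C20 from one auxiliary-controlled aldol and leaves only C21 to thermodynamics. Alternative 3 fixes C21 and C17 well but opens two new stereochemical questions (C20 integrity, C19 reduction).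

Key step: step 9

Remark on the chemistry: the descriptors used below (5S, 10R, 16S, 17R, 19S, 20R, 21R for the target) follow from its SMILES; commercial (−)-B-allyldiisopinocampheylborane is taken to be the reagent derived from (+)-α-pinene, and (E)-1-bromopropene to be the pure E isomer.

## Steps

Step 1
Reactants: 1 (R)-benzyl glycidyl ether; 2 vinylmagnesium bromide (CH2=CHMgBr)
Product: 3 (R)-1-(benzyloxy)pent-4-en-2-ol
Conditions: CuI (10 mol%), THF, −40 → −20 °C; aq. NH4Cl
Reagents that add atoms: none
Why: Copper-catalysed Grignard opening of a terminal epoxide at the unsubstituted carbon (SN2) should give the homoallylic alcohol; C17 comes unchanged from 1.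

Step 2
Reactants: 3 (R)-1-(benzyloxy)pent-4-en-2-ol
Product: 4 (R)-{[1-(benzyloxy)pent-4-en-2-yl]oxy}triethylsilane
Conditions: Et3SiCl, imidazole, CH2Cl2, 0 °C → rt
Reagents that add atoms: chlorotriethylsilane, CC[Si](Cl)(CC)CC
Why: Standard silylation of a secondary alcohol; the triethylsilyl group is chosen because it can later be removed by dilute acid in the presence of the triisopropylsilyl ether on O19.

Step 3
Reactants: 4 (R)-{[1-(benzyloxy)pent-4-en-2-yl]oxy}triethylsilane
Product: 5 (R)-4-(benzyloxy)-3-(triethylsilyloxy)butanal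
Conditions: O3, CH2Cl2, −78 °C (to first blue colour); PPh3, −78 °C → rt
Reagents that add atoms: ozone, [O-][O+]=O
Why: Ozonolysis with reductive work-up should cleave the terminal alkene to the C19 aldehyde; stopping at the end point protects the benzyl ether, and the β-silyloxy aldehyde is used without delay.

Step 4
Reactants: 5 (R)-4-(benzyloxy)-3-(triethylsilyloxy)butanal; 6 (R)-4-benzyl-3-propionyl-1,3-oxazolidin-2-one
Product: 8 (R)-4-benzyl-3-[(2R,3S,5R)-6-(benzyloxy)-3-hydroxy-2-methyl-5-(triethylsilyloxy)hexanoyl]-1,3-oxazolidin-2-one, via Z-boron enolate 7 (not isolated)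
Conditions: Bu2BOTf, iPr2NEt, CH2Cl2, 0 °C; 5, −78 → 0 °C; pH 7 buffer, MeOH, H2O2, 0 °C
Reagents that add atoms: none
Why: Evans syn-aldol through a closed chair transition state of the Z-boron enolate; the auxiliary, not C17, decides the face, so the (R)-auxiliary should give the 19S,20R (2R,3S) syn adduct.

Step 5
Reactants: 8 (R)-4-benzyl-3-[(2R,3S,5R)-6-(benzyloxy)-3-hydroxy-2-methyl-5-(triethylsilyloxy)hexanoyl]-1,3-oxazolidin-2-one
Product: 9 (R)-4-benzyl-3-[(2R,3S,5R)-6-(benzyloxy)-2-methyl-5-(triethylsilyloxy)-3-(triisopropylsilyloxy)hexanoyl]-1,3-oxazolidin-2-one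
Conditions: iPr3SiOTf, 2,6-lutidine, CH2Cl2, −78 → 0 °C
Reagents that add atoms: triisopropylsilyl trifluoromethanesulfonate, CC(C)[Si](OS(=O)(=O)C(F)(F)F)(C(C)C)C(C)C
Why: Silyl triflate with a hindered base silylates the aldol hydroxyl without retro-aldol; the bulky group makes O19 a poor nucleophile in the key step and survives all steps up to the last.

Step 6
Reactants: 9 (R)-4-benzyl-3-[(2R,3S,5R)-6-(benzyloxy)-2-methyl-5-(triethylsilyloxy)-3-(triisopropylsilyloxy)hexanoyl]-1,3-oxazolidin-2-one
Product: 10 (2S,3S,5R)-6-(benzyloxy)-2-methyl-5-(triethylsilyloxy)-3-(triisopropylsilyloxy)hexan-1-ol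
Conditions: LiBH4, MeOH (1 equiv), THF, 0 °C
Reagents that add atoms: none
Why: Reductive removal of the oxazolidinone with LiBH4 should give the primary alcohol (C21) and the recoverable auxiliary; both silyl ethers and C20 are unaffected.

Step 7
Reactants: 10 (2S,3S,5R)-6-(benzyloxy)-2-methyl-5-(triethylsilyloxy)-3-(triisopropylsilyloxy)hexan-1-ol
Product: 11 (2R,3S,5R)-6-(benzyloxy)-2-methyl-5-(triethylsilyloxy)-3-(triisopropylsilyloxy)hexanal
Conditions: Dess–Martin periodinane, NaHCO3, CH2Cl2, 0 °C → rt
Reagents that add atoms: none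
Why: Buffered periodinane oxidation is neutral enough to keep the α-methyl aldehyde configurationally intact and the triethylsilyl ether in place; the aldehyde is used crude.

Step 8
Reactants: 11 (2R,3S,5R)-6-(benzyloxy)-2-methyl-5-(triethylsilyloxy)-3-(triisopropylsilyloxy)hexanal; 12 (E)-1-bromoprop-1-ene
Product: 15 (2R,4S,5S,6RS,7E)-1-(benzyloxy)-5-methyl-4-(triisopropylsilyloxy)non-7-ene-2,6-diol, via (E)-prop-1-enyllithium 13 (not isolated), via triethylsilyl ether 14 (not isolated)
Conditions: 12, t-BuLi (2 equiv), Et2O, −78 °C; 11, THF, −78 °C; then 1 M aq. HCl, THF, 0 °C → rt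
Reagents that add atoms: none
Why: Bromine–lithium exchange retains the E geometry and 1,2-addition to the aldehyde is faster than enolisation; no facial control at C21 is needed because both epimers feed the same cation in step 9. Dilute acid then cleaves the triethylsilyl ether while the triisopropylsilyl ether should stay, so O17 is freed only after the aldehyde is consumed and no lactol can form.

Step 9
Reactants: 15 (2R,4S,5S,6RS,7E)-1-(benzyloxy)-5-methyl-4-(triisopropylsilyloxy)non-7-ene-2,6-diol
Product: 16 (2R,3S,4S,6R)-6-[(benzyloxy)methyl]-3-methyl-2-[(E)-prop-1-enyl]-4-(triisopropylsilyloxy)oxane (2,6-cis)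
Conditions: FeCl3·6H2O (5–10 mol%), CH2Cl2, rt
Reagents that add atoms: none
Why: Hydrated FeCl3 (trivalent iron as Lewis acid and source of Brønsted acid) turns the C21 hydroxyl into a leaving group and releases the planar C21–C22–C23 allyl cation, the same species from either C21 epimer. The C17 hydroxyl adds to the C21 terminus in a 6-exo closure through a chair; attack at C23 would need an eight-membered ring, and the silylated O19 and benzylated O16 are poor nucleophiles. The closest known reaction type is the FeCl3-catalysed dehydrative cyclisation of hydroxy allylic alcohols and acetates to 2,6-cis-disubstituted oxanes. Because 16 is itself an allylic ether it can re-ionise under the same conditions, so C21 is set by thermodynamics and not by the configuration of 15. The fixed centres C17, C19 and C20 decide the outcome: the cis isomer has CH2OBn and propenyl equatorial with the silyloxy and methyl groups axial, whereas the trans isomer must either place the propenyl group axial and syn to the axial C19 oxygen or flip to a chair with the C17 substituent axial. The E alkene follows from the extended allyl cation and the same equilibration. The step needs O17 over O19 selectivity, 2,6-cis over trans and E over Z, and should leave the benzyl and triisopropylsilyl ethers untouched.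

Step 10
Reactants: 16 (2R,3S,4S,6R)-6-[(benzyloxy)methyl]-3-methyl-2-[(E)-prop-1-enyl]-4-(triisopropylsilyloxy)oxane
Product: 17 [(2R,4S,5S,6R)-5-methyl-6-[(E)-prop-1-enyl]-4-(triisopropylsilyloxy)oxan-2-yl]methanol
Conditions: lithium 4,4'-di-tert-butylbiphenylide (LiDBB, ca. 3 equiv), THF, −78 °C; aq. NH4Cl
Reagents that add atoms: none
Why: Electron transfer into the benzyl arene and loss of the benzyl fragment is fast at −78 °C, whereas an isolated alkene and its allylic C–O bond lack a low-lying acceptor orbital and should survive; hydrogenolysis is excluded by the propenyl group.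

Step 11
Reactants: 17 [(2R,4S,5S,6R)-5-methyl-6-[(E)-prop-1-enyl]-4-(triisopropylsilyloxy)oxan-2-yl]methanol
Product: 18 (2R,4S,5S,6R)-5-methyl-6-[(E)-prop-1-enyl]-4-(triisopropylsilyloxy)oxane-2-carbaldehyde
Conditions: Dess–Martin periodinane, NaHCO3, CH2Cl2, 0 °C → rt
Reagents that add atoms: none
Why: Neutral periodinane oxidation should give the α-alkoxy aldehyde without epimerising the equatorial C17 centre; it is used directly in step 22.

Step 12
Reactants: 19 (S)-4-benzyl-3-propionyl-1,3-oxazolidin-2-one; 20 propargyl bromide (3-bromoprop-1-yne)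
Product: 22 (S)-4-benzyl-3-[(R)-2-methylpent-4-ynoyl]-1,3-oxazolidin-2-one, via sodium Z-enolate 21 (not isolated)
Conditions: NaN(SiMe3)2, THF, −78 °C; 20, −78 → −45 °C
Reagents that add atoms: none
Why: Evans alkylation: the chelated Z-enolate is attacked by the reactive propargylic halide on the face opposite the benzyl group, which should set C10 as R.

Step 13
Reactants: 22 (S)-4-benzyl-3-[(R)-2-methylpent-4-ynoyl]-1,3-oxazolidin-2-one
Product: 23 (R)-2-methylpent-4-yn-1-ol
Conditions: LiBH4, H2O (1 equiv), Et2O, 0 °C
Reagents that add atoms: none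
Why: Reductive cleavage of the imide gives the primary alcohol (C9) without touching C10; the volatile product is concentrated with care.

Step 14
Reactants: 23 (R)-2-methylpent-4-yn-1-ol; 24 (E)-(2-bromovinyl)trimethylsilane
Product: 26 (2R,4E,6E)-2,4-dimethyl-7-(trimethylsilyl)hepta-4,6-dien-1-ol, via alkenylalane 25 (not isolated)
Conditions: Me3Al (3 equiv), Cp2ZrCl2 (25 mol%), ClCH2CH2Cl, 0 °C → rt; then 24, Pd(PPh3)4 (5 mol%), ZnCl2, THF, rt; dilute aq. HCl
Reagents that add atoms: trimethylaluminium, C[Al](C)C
Why: Zirconium-catalysed syn-carboalumination of the terminal alkyne (Negishi), tolerated by the aluminium alkoxide of the free alcohol, places the methyl on C12 and aluminium on C13 with E geometry. Palladium-catalysed alkenyl–alkenyl coupling, assisted by ZnCl2, should then join C13 to C14 with retention at both partners; the silyl group masks the future C15 iodide through the later palladium step.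

Step 15
Reactants: 26 (2R,4E,6E)-2,4-dimethyl-7-(trimethylsilyl)hepta-4,6-dien-1-ol
Product: 27 (2R,4E,6E)-2,4-dimethyl-7-(trimethylsilyl)hepta-4,6-dienal
Conditions: Dess–Martin periodinane, NaHCO3, CH2Cl2, 0 °C
Reagents that add atoms: none
Why: Neutral oxidation to the α-methyl aldehyde (C9), used at once to avoid epimerisation at C10.

Step 16
Reactants: 27 (2R,4E,6E)-2,4-dimethyl-7-(trimethylsilyl)hepta-4,6-dienal; 28 ethyltriphenylphosphonium iodide
Product: 30 [(1E,3E,6R,7Z)-8-iodo-4,6-dimethylnona-1,3,7-trienyl]trimethylsilane, via iodo ylide 29 (not isolated)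
Conditions: 28, n-BuLi, THF, rt; I2, −78 °C; NaN(SiMe3)2, −20 °C; 27, −78 → −20 °C
Reagents that add atoms: iodine, II
Why: Stork–Zhao-type olefination with the α-iodoethylidene ylide is kinetically Z-selective with α-branched aldehydes, so the iodine should end up cis to C10, the place later taken by C7. The weakly basic ylide should not epimerise C10.

Step 17
Reactants: 30 [(1E,3E,6R,7Z)-8-iodo-4,6-dimethylnona-1,3,7-trienyl]trimethylsilane; 31 acrolein (prop-2-enal)
Product: 32 (2E,4Z,6R,8E,10E)-4,6,8-trimethyl-11-(trimethylsilyl)undeca-2,4,8,10-tetraenal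
Conditions: Pd(OAc)2 (10 mol%), Bu4NCl, NaHCO3, DMF, rt, dark
Reagents that add atoms: none
Why: Heck vinylation under ligand-free phase-transfer conditions at room temperature: carbopalladation of the electron-poor alkene and syn β-hydride elimination should give the E enal (C6=C7) with retention of the Z geometry of the iodide. The vinylsilane is far less reactive than acrolein.

Step 18
Reactants: 32 (2E,4Z,6R,8E,10E)-4,6,8-trimethyl-11-(trimethylsilyl)undeca-2,4,8,10-tetraenal
Product: 33 (2E,4Z,6R,8E,10E)-11-iodo-4,6,8-trimethylundeca-2,4,8,10-tetraenal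
Conditions: N-iodosuccinimide, 2,6-lutidine, (CF3)2CHOH, 0 °C, dark
Reagents that add atoms: N-iodosuccinimide, O=C1CCC(=O)N1I
Why: Iododesilylation: ipso attack at C15 gives a cation that is β to silicon and tertiary-allylic at C12, and loss of silicon restores the E alkene with retention. The C6–C9 diene is conjugated to the aldehyde at this stage and should therefore be much less nucleophilic.

Step 19
Reactants: 33 (2E,4Z,6R,8E,10E)-11-iodo-4,6,8-trimethylundeca-2,4,8,10-tetraenal; 34 (−)-B-allyldiisopinocampheylborane
Product: 35 (4S,5E,7Z,9R,11E,13E)-14-iodo-7,9,11-trimethyltetradeca-1,5,7,11,13-pentaen-4-ol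
Conditions: 34, Et2O, −78 °C; then NaBO3·4H2O, THF/H2O, rt
Reagents that add atoms: none
Why: Brown allylboration through a closed chair transition state; the reagent from (+)-α-pinene adds to the Si face of unhindered and conjugated aldehydes, which here should give 5S (4S in this name). The remote C10 centre plays no part, and addition is 1,2.

Step 20
Reactants: 35 (4S,5E,7Z,9R,11E,13E)-14-iodo-7,9,11-trimethyltetradeca-1,5,7,11,13-pentaen-4-ol; 36 acryloyl chloride
Product: 37 (4S,5E,7Z,9R,11E,13E)-14-iodo-7,9,11-trimethyltetradeca-1,5,7,11,13-pentaen-4-yl prop-2-enoate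
Conditions: iPr2NEt, CH2Cl2, −78 → 0 °C
Reagents that add atoms: none
Why: O-Acylation of the secondary alcohol under cold, non-nucleophilic basic conditions, which should avoid ionisation or rearrangement of the dienylic ester.

Step 21
Reactants: 37 (4S,5E,7Z,9R,11E,13E)-14-iodo-7,9,11-trimethyltetradeca-1,5,7,11,13-pentaen-4-yl prop-2-enoate
Product: 38 (6S)-6-[(1E,3Z,5R,7E,9E)-10-iodo-3,5,7-trimethyldeca-1,3,7,9-tetraenyl]-5,6-dihydro-2H-pyran-2-one
Conditions: second-generation Grubbs catalyst RuCl2(=CHPh)(PCy3)(H2IMes) (5 mol%), CH2Cl2 (5 mM), 40 °C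
Reagents that add atoms: none
Why: Ring-closing metathesis of an acrylate with a terminal allyl group: the catalyst loads on the monosubstituted alkene and closes the six-membered enoate with loss of ethylene. The internal, conjugated and iodo-substituted alkenes are much slower partners, and closure onto C6=C7 would give a less favoured five-membered ring.

Step 22
Reactants: 18 (2R,4S,5S,6R)-5-methyl-6-[(E)-prop-1-enyl]-4-(triisopropylsilyloxy)oxane-2-carbaldehyde; 38 (6S)-6-[(1E,3Z,5R,7E,9E)-10-iodo-3,5,7-trimethyldeca-1,3,7,9-tetraenyl]-5,6-dihydro-2H-pyran-2-one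
Product: 40 (6S)-6-[(1E,3Z,5R,7E,9E,11S)-11-hydroxy-3,5,7-trimethyl-11-[(2R,4S,5S,6R)-5-methyl-6-[(E)-prop-1-enyl]-4-(triisopropylsilyloxy)oxan-2-yl]undeca-1,3,7,9-tetraenyl]-5,6-dihydro-2H-pyran-2-one, via alkenylchromium dichloride 39 (not isolated)
Conditions: CrCl2 (8 equiv), NiCl2 (1 mol%), DMSO, rt
Reagents that add atoms: none
Why: Nozaki–Hiyama–Kishi coupling: nickel inserts into the C15–I bond with retention, the alkenyl group passes to trivalent chromium, and the alkenylchromium adds to the aldehyde only, leaving lactone and dienes alone. A polar Felkin–Anh approach anti to the ring oxygen at C17 should favour the 16S (anti) carbinol; the minor epimer is removed by chromatography.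

Step 23
Reactants: 40 (6S)-6-[(1E,3Z,5R,7E,9E,11S)-11-hydroxy-3,5,7-trimethyl-11-[(2R,4S,5S,6R)-5-methyl-6-[(E)-prop-1-enyl]-4-(triisopropylsilyloxy)oxan-2-yl]undeca-1,3,7,9-tetraenyl]-5,6-dihydro-2H-pyran-2-one
Product: 41 (6S)-6-[(1E,3Z,5R,7E,9E,11S)-11-hydroxy-11-[(2R,4S,5R,6R)-4-hydroxy-5-methyl-6-[(E)-prop-1-enyl]oxan-2-yl]-3,5,7-trimethylundeca-1,3,7,9-tetraenyl]-5,6-dihydro-2H-pyran-2-one (target)
Conditions: HF·pyridine, pyridine, THF, 0 °C → rt
Reagents that add atoms: none
Why: Fluoride-driven cleavage of the silyl ether in a pyridine-buffered medium, which should be mild enough for the lactone and the dienylic C16 carbinol; no stereocentre is involved.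

## Compound list

1 | (R)-benzyl glycidyl ether | C(OCc1ccccc1)[C@H]1CO1 | starting material
2 | vinylmagnesium bromide (CH2=CHMgBr) | C=C[Mg]Br | starting material
3 | (R)-1-(benzyloxy)pent-4-en-2-ol | c1ccccc1COC[C@H](O)CC=C | intermediate
4 | (R)-{[1-(benzyloxy)pent-4-en-2-yl]oxy}triethylsilane | c1ccccc1COC[C@H](O[Si](CC)(CC)CC)CC=C | intermediate
5 | (R)-4-(benzyloxy)-3-(triethylsilyloxy)butanal | c1ccccc1COC[C@H](O[Si](CC)(CC)CC)CC=O | intermediate
6 | (R)-4-benzyl-3-propionyl-1,3-oxazolidin-2-one | CCC(=O)N1[C@H](Cc2ccccc2)COC1=O | starting material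
7 | Z-dibutylboron enolate of 6 | C/C=C(\OB(CCCC)CCCC)N1[C@H](Cc2ccccc2)COC1=O | intermediate (not isolated)
8 | (R)-4-benzyl-3-[(2R,3S,5R)-6-(benzyloxy)-3-hydroxy-2-methyl-5-(triethylsilyloxy)hexanoyl]-1,3-oxazolidin-2-one | c1ccccc1COC[C@H](O[Si](CC)(CC)CC)C[C@H](O)[C@@H](C)C(=O)N1[C@H](Cc2ccccc2)COC1=O | intermediate
9 | (R)-4-benzyl-3-[(2R,3S,5R)-6-(benzyloxy)-2-methyl-5-(triethylsilyloxy)-3-(triisopropylsilyloxy)hexanoyl]-1,3-oxazolidin-2-one | c1ccccc1COC[C@H](O[Si](CC)(CC)CC)C[C@H](O[Si](C(C)C)(C(C)C)C(C)C)[C@@H](C)C(=O)N1[C@H](Cc2ccccc2)COC1=O | intermediate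
10 | (2S,3S,5R)-6-(benzyloxy)-2-methyl-5-(triethylsilyloxy)-3-(triisopropylsilyloxy)hexan-1-ol | c1ccccc1COC[C@H](O[Si](CC)(CC)CC)C[C@H](O[Si](C(C)C)(C(C)C)C(C)C)[C@@H](C)CO | intermediate
11 | (2R,3S,5R)-6-(benzyloxy)-2-methyl-5-(triethylsilyloxy)-3-(triisopropylsilyloxy)hexanal | c1ccccc1COC[C@H](O[Si](CC)(CC)CC)C[C@H](O[Si](C(C)C)(C(C)C)C(C)C)[C@@H](C)C=O | intermediate
12 | (E)-1-bromoprop-1-ene | C/C=C/Br | starting material
13 | (E)-prop-1-enyllithium | C/C=C/[Li] | intermediate (not isolated)
14 | (2R,4S,5S,6RS,7E)-1-(benzyloxy)-5-methyl-2-(triethylsilyloxy)-4-(triisopropylsilyloxy)non-7-en-6-ol | c1ccccc1COC[C@H](O[Si](CC)(CC)CC)C[C@H](O[Si](C(C)C)(C(C)C)C(C)C)[C@@H](C)C(O)/C=C/C | intermediate (not isolated)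
15 | (2R,4S,5S,6RS,7E)-1-(benzyloxy)-5-methyl-4-(triisopropylsilyloxy)non-7-ene-2,6-diol | c1ccccc1COC[C@H](O)C[C@H](O[Si](C(C)C)(C(C)C)C(C)C)[C@@H](C)C(O)/C=C/C | intermediate
16 | (2R,3S,4S,6R)-6-[(benzyloxy)methyl]-3-methyl-2-[(E)-prop-1-enyl]-4-(triisopropylsilyloxy)oxane | C/C=C/[C@H]1O[C@@H](COCc2ccccc2)C[C@H](O[Si](C(C)C)(C(C)C)C(C)C)[C@H]1C | intermediate
17 | [(2R,4S,5S,6R)-5-methyl-6-[(E)-prop-1-enyl]-4-(triisopropylsilyloxy)oxan-2-yl]methanol | C/C=C/[C@H]1O[C@@H](CO)C[C@H](O[Si](C(C)C)(C(C)C)C(C)C)[C@H]1C | intermediate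
18 | (2R,4S,5S,6R)-5-methyl-6-[(E)-prop-1-enyl]-4-(triisopropylsilyloxy)oxane-2-carbaldehyde | C/C=C/[C@H]1O[C@@H](C=O)C[C@H](O[Si](C(C)C)(C(C)C)C(C)C)[C@H]1C | intermediate
19 | (S)-4-benzyl-3-propionyl-1,3-oxazolidin-2-one | CCC(=O)N1[C@@H](Cc2ccccc2)COC1=O | starting material
20 | propargyl bromide (3-bromoprop-1-yne) | C#CCBr | starting material
21 | sodium Z-enolate of 19 | C/C=C(\[O-])N1[C@@H](Cc2ccccc2)COC1=O.[Na+] | intermediate (not isolated)
22 | (S)-4-benzyl-3-[(R)-2-methylpent-4-ynoyl]-1,3-oxazolidin-2-one | C#CC[C@@H](C)C(=O)N1[C@@H](Cc2ccccc2)COC1=O | intermediate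
23 | (R)-2-methylpent-4-yn-1-ol | C#CC[C@@H](C)CO | intermediate
24 | (E)-(2-bromovinyl)trimethylsilane | Br/C=C/[Si](C)(C)C | starting material
25 | dimethyl[(1E,4R)-5-(dimethylalumanyloxy)-2,4-dimethylpent-1-enyl]alumane | C[Al](C)/C=C(\C)C[C@@H](C)CO[Al](C)C | intermediate (not isolated)
26 | (2R,4E,6E)-2,4-dimethyl-7-(trimethylsilyl)hepta-4,6-dien-1-ol | C[Si](C)(C)/C=C/C=C(\C)C[C@@H](C)CO | intermediate
27 | (2R,4E,6E)-2,4-dimethyl-7-(trimethylsilyl)hepta-4,6-dienal | C[Si](C)(C)/C=C/C=C(\C)C[C@@H](C)C=O | intermediate
28 | ethyltriphenylphosphonium iodide | CC[P+](c1ccccc1)(c1ccccc1)c1ccccc1.[I-] | starting material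
29 | (1-iodoethylidene)triphenylphosphorane | CC(I)=P(c1ccccc1)(c1ccccc1)c1ccccc1 | intermediate (not isolated)
30 | [(1E,3E,6R,7Z)-8-iodo-4,6-dimethylnona-1,3,7-trienyl]trimethylsilane | C[Si](C)(C)/C=C/C=C(\C)C[C@@H](C)/C=C(C)\I | intermediate
31 | acrolein (prop-2-enal) | C=CC=O | starting material
32 | (2E,4Z,6R,8E,10E)-4,6,8-trimethyl-11-(trimethylsilyl)undeca-2,4,8,10-tetraenal | C[Si](C)(C)/C=C/C=C(\C)C[C@@H](C)/C=C(C)\C=C\C=O | intermediate
33 | (2E,4Z,6R,8E,10E)-11-iodo-4,6,8-trimethylundeca-2,4,8,10-tetraenal | I/C=C/C=C(\C)C[C@@H](C)/C=C(C)\C=C\C=O | intermediate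
34 | (−)-B-allyldiisopinocampheylborane | C=CCB([C@@H]1C[C@@H]2C[C@H]([C@H]1C)C2(C)C)[C@@H]1C[C@@H]2C[C@H]([C@H]1C)C2(C)C | starting material
35 | (4S,5E,7Z,9R,11E,13E)-14-iodo-7,9,11-trimethyltetradeca-1,5,7,11,13-pentaen-4-ol | I/C=C/C=C(\C)C[C@@H](C)/C=C(C)\C=C\[C@@H](O)CC=C | intermediate
36 | acryloyl chloride | C=CC(=O)Cl | starting material
37 | (4S,5E,7Z,9R,11E,13E)-14-iodo-7,9,11-trimethyltetradeca-1,5,7,11,13-pentaen-4-yl prop-2-enoate | I/C=C/C=C(\C)C[C@@H](C)/C=C(C)\C=C\[C@@H](OC(=O)C=C)CC=C | intermediate
38 | (6S)-6-[(1E,3Z,5R,7E,9E)-10-iodo-3,5,7-trimethyldeca-1,3,7,9-tetraenyl]-5,6-dihydro-2H-pyran-2-one | I/C=C/C=C(\C)C[C@@H](C)/C=C(C)\C=C\[C@@H]1CC=CC(=O)O1 | intermediate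
39 | alkenylchromium dichloride derived from 38 (trivalent chromium) | Cl[Cr](Cl)/C=C/C=C(\C)C[C@@H](C)/C=C(C)\C=C\[C@@H]1CC=CC(=O)O1 | intermediate (not isolated)
40 | (6S)-6-[(1E,3Z,5R,7E,9E,11S)-11-hydroxy-3,5,7-trimethyl-11-[(2R,4S,5S,6R)-5-methyl-6-[(E)-prop-1-enyl]-4-(triisopropylsilyloxy)oxan-2-yl]undeca-1,3,7,9-tetraenyl]-5,6-dihydro-2H-pyran-2-one | C/C=C/[C@H]1O[C@@H]([C@@H](O)/C=C/C=C(\C)C[C@@H](C)/C=C(C)\C=C\[C@@H]2CC=CC(=O)O2)C[C@H](O[Si](C(C)C)(C(C)C)C(C)C)[C@H]1C | intermediate
41 | (6S)-6-[(1E,3Z,5R,7E,9E,11S)-11-hydroxy-11-[(2R,4S,5R,6R)-4-hydroxy-5-methyl-6-[(E)-prop-1-enyl]oxan-2-yl]-3,5,7-trimethylundeca-1,3,7,9-tetraenyl]-5,6-dihydro-2H-pyran-2-one | C/C=C/[C@H]1O[C@@H]([C@@H](O)/C=C/C=C(\C)C[C@@H](C)/C=C(C)\C=C\[C@@H]2CC=CC(=O)O2)C[C@H](O)[C@H]1C | target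

## Step count and least certain steps

Total: 23 steps. Longest linear sequence: 13 steps (steps 1–11, 22, 23); the second branch (steps 12–21) joins at step 22.

Step 9 (key step). The most likely failure is an equilibrium that does not lie far enough on the side of the 2,6-cis isomer. The trans isomer can escape the syn-axial clash by flipping to a chair with only the C17 substituent axial, so the energy gap is an estimate of about one to two kcal/mol. Other possible processes are loss of a proton from C20 of the cation to give a diene, and capture at C23 by O19 after silyl loss. The fallback avoids the cation and sets C21 by hydride delivery. It sets out from 10. Pyridinium p-toluenesulfonate in methanol should remove the triethylsilyl group to give (2S,3S,5R)-6-(benzyloxy)-2-methyl-3-(triisopropylsilyloxy)hexane-1,5-diol F1. TEMPO with PhI(OAc)2 should oxidise the 1,5-diol to (3R,4S,6R)-6-[(benzyloxy)methyl]-3-methyl-4-(triisopropylsilyloxy)oxan-2-one F2. Addition of 13 at −78 °C should stop at (2RS,3R,4S,6R)-6-[(benzyloxy)methyl]-3-methyl-2-[(E)-prop-1-enyl]-4-(triisopropylsilyloxy)oxan-2-ol F3. Et3SiH with BF3·OEt2 at −78 °C should then reduce the oxocarbenium ion by axial hydride attack, which leaves the propenyl group equatorial, and the route is rejoined at 16.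

Step 22. Poor facial selectivity is the main risk: the Felkin-type preference of alkenylchromium reagents for α-alkoxy aldehydes is moderate, and chelation by chromium would favour the wrong (16R) epimer. The fallback sets C16 by ketone reduction. It sets out from 40 as its mixture with the C16 epimer. MnO2 should oxidise only the dienylic carbinol to (6S)-6-[(1E,3Z,5R,7E,9E)-3,5,7-trimethyl-11-[(2R,4S,5S,6R)-5-methyl-6-[(E)-prop-1-enyl]-4-(triisopropylsilyloxy)oxan-2-yl]-11-oxoundeca-1,3,7,9-tetraenyl]-5,6-dihydro-2H-pyran-2-one F4. Zn(BH4)2 in Et2O at low temperature, through a chelate between the ketone and the ring oxygen, should deliver hydride to the less hindered face and give the anti carbinol, rejoining the route at 40.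

Step 18. The risks are competing iodination of the C6–C9 diene or of the aldehyde enol, and iodine-radical-induced Z to E isomerisation at C8=C9, because N-iodosuccinimide is not fully selective among electron-rich π systems. The fallback introduces the iodide before any second diene exists and avoids palladium afterwards. It sets out from 26 and takes six steps:
- N-iodosuccinimide should give (2R,4E,6E)-7-iodo-2,4-dimethylhepta-4,6-dien-1-ol F5.
- Dess–Martin oxidation gives (2R,4E,6E)-7-iodo-2,4-dimethylhepta-4,6-dienal F6.
- Still–Gennari olefination (methyl 2-[bis(2,2,2-trifluoroethoxy)phosphoryl]propanoate, KN(SiMe3)2, 18-crown-6) should give methyl (2Z,4R,6E,8E)-9-iodo-2,4,6-trimethylnona-2,6,8-trienoate F7.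
- (i-Bu)2AlH gives (2Z,4R,6E,8E)-9-iodo-2,4,6-trimethylnona-2,6,8-trien-1-ol F8.
- MnO2 gives (2Z,4R,6E,8E)-9-iodo-2,4,6-trimethylnona-2,6,8-trienal F9.
- Wittig reaction with (triphenylphosphoranylidene)acetaldehyde rejoins the route at 33.

Step 17. Acrolein can polymerise, the hindered α-methyl vinyl iodide may turn over slowly, and palladium hydride species may scramble the Z alkene. The fallback replaces carbopalladation by a cross-coupling at the alcohol oxidation level. It sets out from 30. Stille coupling with (E)-3-(tributylstannyl)prop-2-en-1-ol (Pd2(dba)3, AsPh3, N-methylpyrrolidone) should give (2E,4Z,6R,8E,10E)-4,6,8-trimethyl-11-(trimethylsilyl)undeca-2,4,8,10-tetraen-1-ol F10, and MnO2 oxidation rejoins the route at 32.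

Step 23. The hindered axial silyl ether may be cleaved slowly, and long exposure to the acidic fluoride medium could ionise the dienylic C16 carbinol or isomerise the dienes. The fallback removes the silyl group before the union. It sets out from 17. Bu4NF should give (2R,3R,4S,6R)-6-(hydroxymethyl)-3-methyl-2-[(E)-prop-1-enyl]oxan-4-ol F11. TEMPO with PhI(OAc)2 should oxidise only the primary alcohol to (2R,4S,5R,6R)-4-hydroxy-5-methyl-6-[(E)-prop-1-enyl]oxane-2-carbaldehyde F12. CrCl2/NiCl2 coupling of F12 with 38, which tolerates the free hydroxyl, reaches 41 directly.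

## Further compounds

F1 | step 9 | (2S,3S,5R)-6-(benzyloxy)-2-methyl-3-(triisopropylsilyloxy)hexane-1,5-diol | c1ccccc1COC[C@H](O)C[C@H](O[Si](C(C)C)(C(C)C)C(C)C)[C@@H](C)CO
F2 | step 9 | (3R,4S,6R)-6-[(benzyloxy)methyl]-3-methyl-4-(triisopropylsilyloxy)oxan-2-one | O=C1O[C@@H](COCc2ccccc2)C[C@H](O[Si](C(C)C)(C(C)C)C(C)C)[C@H]1C
F3 | step 9 | (2RS,3R,4S,6R)-6-[(benzyloxy)methyl]-3-methyl-2-[(E)-prop-1-enyl]-4-(triisopropylsilyloxy)oxan-2-ol | C/C=C/C1(O)O[C@@H](COCc2ccccc2)C[C@H](O[Si](C(C)C)(C(C)C)C(C)C)[C@H]1C
F4 | step 22 | (6S)-6-[(1E,3Z,5R,7E,9E)-3,5,7-trimethyl-11-[(2R,4S,5S,6R)-5-methyl-6-[(E)-prop-1-enyl]-4-(triisopropylsilyloxy)oxan-2-yl]-11-oxoundeca-1,3,7,9-tetraenyl]-5,6-dihydro-2H-pyran-2-one | C/C=C/[C@H]1O[C@@H](C(=O)/C=C/C=C(\C)C[C@@H](C)/C=C(C)\C=C\[C@@H]2CC=CC(=O)O2)C[C@H](O[Si](C(C)C)(C(C)C)C(C)C)[C@H]1C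
F5 | step 18 | (2R,4E,6E)-7-iodo-2,4-dimethylhepta-4,6-dien-1-ol | I/C=C/C=C(\C)C[C@@H](C)CO
F6 | step 18 | (2R,4E,6E)-7-iodo-2,4-dimethylhepta-4,6-dienal | I/C=C/C=C(\C)C[C@@H](C)C=O
F7 | step 18 | methyl (2Z,4R,6E,8E)-9-iodo-2,4,6-trimethylnona-2,6,8-trienoate | I/C=C/C=C(\C)C[C@@H](C)/C=C(C)\C(=O)OC
F8 | step 18 | (2Z,4R,6E,8E)-9-iodo-2,4,6-trimethylnona-2,6,8-trien-1-ol | I/C=C/C=C(\C)C[C@@H](C)/C=C(C)\CO
F9 | step 18 | (2Z,4R,6E,8E)-9-iodo-2,4,6-trimethylnona-2,6,8-trienal | I/C=C/C=C(\C)C[C@@H](C)/C=C(C)\C=O
F10 | step 17 | (2E,4Z,6R,8E,10E)-4,6,8-trimethyl-11-(trimethylsilyl)undeca-2,4,8,10-tetraen-1-ol | C[Si](C)(C)/C=C/C=C(\C)C[C@@H](C)/C=C(C)\C=C\CO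
F11 | step 23 | (2R,3R,4S,6R)-6-(hydroxymethyl)-3-methyl-2-[(E)-prop-1-enyl]oxan-4-ol | C/C=C/[C@H]1O[C@@H](CO)C[C@H](O)[C@H]1C
F12 | step 23 | (2R,4S,5R,6R)-4-hydroxy-5-methyl-6-[(E)-prop-1-enyl]oxane-2-carbaldehyde | C/C=C/[C@H]1O[C@@H](C=O)C[C@H](O)[C@H]1C
A1 | alternative 1 | chloroacetaldehyde | ClCC=O
A2 | alternative 1 | acetaldehyde | CC=O
A3 | alternative 1 | (3R,5S)-6-chloro-2,4,6-trideoxyhexopyranose (anomer mixture) | ClC[C@@H]1C[C@@H](O)CC(O)O1
A4 | alternative 1 | (S)-6-(chloromethyl)-5,6-dihydro-2H-pyran-2-one | ClC[C@@H]1CC=CC(=O)O1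
A5 | alternative 2 | (S)-2-methylbut-3-enyl 2-methylprop-2-enoate | C=C(C)C(=O)OC[C@@H](C)C=C
A6 | alternative 2 | (S)-3,5-dimethyl-5,6-dihydro-2H-pyran-2-one | CC1=C[C@H](C)COC1=O
A7 | alternative 3 | all-cis 2-(benzyloxymethyl)-5-methyl-4-methylidene-6-[(E)-prop-1-enyl]-1,3-dioxane | C/C=C/[C@H]1O[C@@H](COCc2ccccc2)OC(=C)[C@H]1C
A8 | alternative 3 | all-cis 6-(benzyloxymethyl)-3-methyl-2-[(E)-prop-1-enyl]oxan-4-one | C/C=C/[C@H]1O[C@@H](COCc2ccccc2)CC(=O)[C@H]1C
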